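**Retrosynthetic overview**
1. Target 31 ⇐ TES ether 30 ⇐ Shi epoxidation of 29 (side-chain oxirane, formed last) ⇐ angeloylation of 26 ⇐ cross-metathesis of 24 ⇐ allylboration of enal 21 (C8–C9 bond).
2. Enal 21 ⇐ α-methylenation of aldehyde 19 ⇐ oxidised ring 17, whose two-carbon arm on C6 is carried as a NAP-protected alcohol.
3. 17 ⇐ hydroxyl-directed epoxidation of 15 (ring epoxide, formed second) ⇐ Luche reduction of 14 ⇐ Mitsunobu union of ketol 13 with acid 2 (inversion at C1).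
4. 13 ⇐ Rubottom oxidation of enone 10 ⇐ organocatalytic Michael/aldol annulation of enal 6 with β-ketoester 7 (the only carbocycle, formed first).
5. Acid 2 ⇐ tiglic acid 1 by enzymatic C=C reduction (2-enoate reductase).

Assumption: the usual steric model for (S)-diarylprolinol silyl ethers (attack anti to the CAr2OSiMe3 group of the s-trans (E)-iminium ion) holds for enal 6, so the (S)-catalyst gives (S)-10.
Locants C1–C11 in the Why lines are those of the target skeleton: ring C1 (O-2-methylbutanoyl), C2 (OH), C3–C4 (epoxide, CH3 on C3), C5, C6 (side chain); chain C7 (=CH2), C8 (O-angeloyl), C9, C10–C11 (epoxide).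

**Route**

Step 1
Reactants: 1 (2E)-2-methylbut-2-enoic acid (tiglic acid)
Product: 2 (2R)-2-methylbutanoic acid
Conditions: 2-enoate reductase (ene-reductase class, EC 1.3.1.31; Clostridium tyrobutyricum cells), H2 (1 atm), methyl viologen (cat.), phosphate buffer pH 7.0, 35 °C, anaerobic; then HCl, Et2O
Reagents that add atoms: none
Why: The 2-enoate reductase, whose native substrates are (E)-2-alkyl-2-enoates, performs an asymmetric conjugate reduction, delivering hydride to C3 and a proton to C2 anti across one face of bound tiglate, which sets the (R) α-stereocentre (the first stereocentre of the route) in high ee.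

Step 2
Reactants: 3 but-3-en-1-ol
Product: 4 2-[(but-3-en-1-yloxy)methyl]naphthalene
Conditions: NaH, Bu4NI (cat.), THF, 0 °C to rt
Reagents that add atoms: 2-(bromomethyl)naphthalene, BrCc1ccc2ccccc2c1
Why: Williamson etherification of the primary alkoxide with a benzylic bromide installs a 2-naphthylmethyl (NAP) ether that tolerates acid, base and peracid yet is removed oxidatively later.

Step 3
Reactants: 4 2-[(but-3-en-1-yloxy)methyl]naphthalene; 5 (2E)-but-2-enal
Product: 6 (2E)-5-(naphthalen-2-ylmethoxy)pent-2-enal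
Conditions: Hoveyda–Grubbs II (2.5 mol%), 5 (4 equiv), CH2Cl2, 40 °C
Reagents that add atoms: none
Why: Olefin cross-metathesis between a type I terminal alkene and crotonaldehyde in excess is E-selective and is driven by loss of propene.

Step 4
Reactants: 6 (2E)-5-(naphthalen-2-ylmethoxy)pent-2-enal; 7 tert-butyl 3-oxopentanoate
Product: 10 (5S)-2-methyl-5-[2-(naphthalen-2-ylmethoxy)ethyl]cyclohex-2-en-1-one, via Michael adduct 8 (not isolated), via keto aldehyde 9 (not isolated)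
Conditions: (S)-α,α-bis[3,5-bis(trifluoromethyl)phenyl]prolinol TMS ether (10 mol%), PhCO2H (10 mol%), toluene, rt; then p-TsOH·H2O (20 mol%), toluene, 80 °C
Reagents that add atoms: none
Why: Organocatalytic iminium-ion Michael addition of the β-ketoester to the enal (the nucleophile adds to the face opposite the CAr2OSiMe3 group and so sets C6 as S), followed by acid-promoted tert-butyl ester loss, decarboxylation and intramolecular aldol condensation (a Robinson-type annulation), gives the carvone-like enone.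

Step 5
Reactants: 10 (5S)-2-methyl-5-[2-(naphthalen-2-ylmethoxy)ethyl]cyclohex-2-en-1-one
Product: 13 (5S,6S)-6-hydroxy-2-methyl-5-[2-(naphthalen-2-ylmethoxy)ethyl]cyclohex-2-en-1-one, via silyl dienol ether 11 (not isolated), via silyloxy ketone 12 (not isolated)
Conditions: LDA, THF, −78 °C, then TMSCl; mCPBA, hexane/CH2Cl2, −15 °C; 1 M HCl, THF, 0 °C
Reagents that add atoms: mCPBA (3-chloroperoxybenzoic acid), OOC(=O)c1cccc(Cl)c1
Why: Rubottom oxidation: kinetic α′-deprotonation gives the cross-conjugated silyl dienol ether, whose electron-rich enol ether bond is epoxidised anti to the adjacent C6 substituent, so that silyl migration and hydrolysis give the ketol with C1–OH trans to the C6 arm.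

Step 6
Reactants: 13 (5S,6S)-6-hydroxy-2-methyl-5-[2-(naphthalen-2-ylmethoxy)ethyl]cyclohex-2-en-1-one; 2 (2R)-2-methylbutanoic acid
Product: 14 (1R,6S)-3-methyl-6-[2-(naphthalen-2-ylmethoxy)ethyl]-2-oxocyclohex-3-en-1-yl (2R)-2-methylbutanoate
Conditions: PPh3, DIAD, toluene, 0 °C to rt
Reagents that add atoms: none
Why: Mitsunobu esterification: the acyloin carbon, activated as its oxyphosphonium ion next to the carbonyl group, undergoes SN2 displacement by the carboxylate with inversion, which places the C1 ester cis to the C6 arm and turns any minor enantiomer of 13 into a separable diastereomer.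

Step 7
Reactants: 14 (1R,6S)-3-methyl-6-[2-(naphthalen-2-ylmethoxy)ethyl]-2-oxocyclohex-3-en-1-yl (2R)-2-methylbutanoate
Product: 15 (1R,2S,6S)-2-hydroxy-3-methyl-6-[2-(naphthalen-2-ylmethoxy)ethyl]cyclohex-3-en-1-yl (2R)-2-methylbutanoate
Conditions: NaBH4, CeCl3·7H2O, MeOH, −78 °C; AcOH quench
Reagents that add atoms: none
Why: Luche 1,2-reduction: the hard cerium borohydride attacks the enone carbonyl on the face anti to the axial C1 acyloxy group (the same axial trajectory that takes carvone to cis-carveol), giving the C2 alcohol cis to the C1 ester and the C6 arm without touching the ester.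

Step 8
Reactants: 15 (1R,2S,6S)-2-hydroxy-3-methyl-6-[2-(naphthalen-2-ylmethoxy)ethyl]cyclohex-3-en-1-yl (2R)-2-methylbutanoate
Product: 16 (1R,2R,3R,4R,6S)-2-hydroxy-1-methyl-4-[2-(naphthalen-2-ylmethoxy)ethyl]-7-oxabicyclo[4.1.0]heptan-3-yl (2R)-2-methylbutanoate
Conditions: VO(acac)2 (5 mol%), t-BuOOH (decane), CH2Cl2, 0 °C to rt
Reagents that add atoms: tert-butyl hydroperoxide, CC(C)(C)OO
Why: Vanadium-catalysed hydroxyl-directed (Sharpless-type) epoxidation delivers the peroxide oxygen to the C3=C4 bond from the face of the coordinated C2 alkoxide, so the epoxide forms syn to the hydroxyl and sets C3 and C4.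

Step 9
Reactants: 16 (1R,2R,3R,4R,6S)-2-hydroxy-1-methyl-4-[2-(naphthalen-2-ylmethoxy)ethyl]-7-oxabicyclo[4.1.0]heptan-3-yl (2R)-2-methylbutanoate
Product: 17 (1S,2R,3R,4R,6S)-1-methyl-4-[2-(naphthalen-2-ylmethoxy)ethyl]-2-[(triethylsilyl)oxy]-7-oxabicyclo[4.1.0]heptan-3-yl (2R)-2-methylbutanoate
Conditions: TESOTf, 2,6-lutidine, CH2Cl2, −78 °C
Reagents that add atoms: triethylsilyl trifluoromethanesulfonate, CC[Si](CC)(CC)OS(=O)(=O)C(F)(F)F
Why: Silylation with the reactive triflate caps the hindered C2 hydroxyl as a TES ether, which blocks acyl migration from O1 and leaves the C8 hydroxyl as the only free one later.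

Step 10
Reactants: 17 (1S,2R,3R,4R,6S)-1-methyl-4-[2-(naphthalen-2-ylmethoxy)ethyl]-2-[(triethylsilyl)oxy]-7-oxabicyclo[4.1.0]heptan-3-yl (2R)-2-methylbutanoate
Product: 18 (1S,2R,3R,4R,6S)-4-(2-hydroxyethyl)-1-methyl-2-[(triethylsilyl)oxy]-7-oxabicyclo[4.1.0]heptan-3-yl (2R)-2-methylbutanoate
Conditions: DDQ, CH2Cl2/pH 7 phosphate buffer (10:1), 0 °C to rt
Reagents that add atoms: none
Why: Oxidative cleavage of the 2-naphthylmethyl ether by DDQ (hydride abstraction, then hydrolysis of the oxocarbenium ion) frees the primary alcohol under near-neutral conditions that spare the epoxide, the ester and the silyl ether.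

Step 11
Reactants: 18 (1S,2R,3R,4R,6S)-4-(2-hydroxyethyl)-1-methyl-2-[(triethylsilyl)oxy]-7-oxabicyclo[4.1.0]heptan-3-yl (2R)-2-methylbutanoate
Product: 19 (1S,2R,3R,4S,6S)-1-methyl-4-(2-oxoethyl)-2-[(triethylsilyl)oxy]-7-oxabicyclo[4.1.0]heptan-3-yl (2R)-2-methylbutanoate
Conditions: TPAP (5 mol%), NMO, 4 Å MS, CH2Cl2, rt
Reagents that add atoms: none
Why: Ley–Griffith (TPAP/NMO) oxidation converts the primary alcohol into the aldehyde under neutral conditions without epimerisation or over-oxidation.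

Step 12
Reactants: 19 (1S,2R,3R,4S,6S)-1-methyl-4-(2-oxoethyl)-2-[(triethylsilyl)oxy]-7-oxabicyclo[4.1.0]heptan-3-yl (2R)-2-methylbutanoate; 20 formaldehyde
Product: 21 (1S,2R,3R,4S,6S)-1-methyl-4-(3-oxoprop-1-en-2-yl)-2-[(triethylsilyl)oxy]-7-oxabicyclo[4.1.0]heptan-3-yl (2R)-2-methylbutanoate
Conditions: 37% aq. HCHO, pyrrolidine (10 mol%), EtCO2H (10 mol%), i-PrOH, 45 °C
Reagents that add atoms: none
Why: Amine/acid-catalysed α-methylenation (Mannich condensation of the enamine with formaldehyde, then β-elimination of the amine) installs the C7 exo-methylene and gives the 2-substituted acrolein.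

Step 13
Reactants: 21 (1S,2R,3R,4S,6S)-1-methyl-4-(3-oxoprop-1-en-2-yl)-2-[(triethylsilyl)oxy]-7-oxabicyclo[4.1.0]heptan-3-yl (2R)-2-methylbutanoate; 22 4,4,5,5-tetramethyl-2-(prop-2-en-1-yl)-1,3,2-dioxaborolane
Product: 24 (1S,2R,3R,4S,6S)-4-[(3S)-3-hydroxyhexa-1,5-dien-2-yl]-1-methyl-2-[(triethylsilyl)oxy]-7-oxabicyclo[4.1.0]heptan-3-yl (2R)-2-methylbutanoate, via boronate ester 23 (not isolated)
Conditions: (S)-TRIP phosphoric acid (5 mol%), toluene, −30 °C; aq. NaHCO3 work-up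
Reagents that add atoms: none
Why: Chiral phosphoric acid-catalysed allylboration through a chair-like six-membered transition state, in which (S)-TRIP steers the allyl group to the Si face of the aldehyde, sets C8 as S under catalyst control, and the aldehyde reacts far faster than any other group present.

Step 14
Reactants: 24 (1S,2R,3R,4S,6S)-4-[(3S)-3-hydroxyhexa-1,5-dien-2-yl]-1-methyl-2-[(triethylsilyl)oxy]-7-oxabicyclo[4.1.0]heptan-3-yl (2R)-2-methylbutanoate; 25 2-methylbut-2-ene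
Product: 26 (1S,2R,3R,4S,6S)-4-[(3S)-3-hydroxy-6-methylhepta-1,5-dien-2-yl]-1-methyl-2-[(triethylsilyl)oxy]-7-oxabicyclo[4.1.0]heptan-3-yl (2R)-2-methylbutanoate
Conditions: Grubbs II (5 mol%), 25 (excess), CH2Cl2, 40 °C, sealed tube
Reagents that add atoms: none
Why: Olefin cross-metathesis of the monosubstituted terminal alkene with excess 2-methylbut-2-ene gives the trisubstituted prenyl-type alkene with loss of propene, the hindered 1,1-disubstituted C7 methylene being unreactive.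

Step 15
Reactants: 26 (1S,2R,3R,4S,6S)-4-[(3S)-3-hydroxy-6-methylhepta-1,5-dien-2-yl]-1-methyl-2-[(triethylsilyl)oxy]-7-oxabicyclo[4.1.0]heptan-3-yl (2R)-2-methylbutanoate; 27 (2Z)-2-methylbut-2-enoic acid (angelic acid)
Product: 29 (1S,2R,3R,4S,6S)-1-methyl-4-[(3S)-6-methyl-3-{[(2Z)-2-methylbut-2-enoyl]oxy}hepta-1,5-dien-2-yl]-2-[(triethylsilyl)oxy]-7-oxabicyclo[4.1.0]heptan-3-yl (2R)-2-methylbutanoate, via mixed anhydride 28 (not isolated)
Conditions: 27, 2,4,6-trichlorobenzoyl chloride, Et3N, toluene, rt; then 26, toluene, 80 °C (no DMAP)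
Reagents that add atoms: none
Why: Yamaguchi-type esterification through the mixed 2,4,6-trichlorobenzoic anhydride, run without DMAP, acylates the C8 alcohol with retention of the (Z) geometry of the angelate.

Step 16
Reactants: 29 (1S,2R,3R,4S,6S)-1-methyl-4-[(3S)-6-methyl-3-{[(2Z)-2-methylbut-2-enoyl]oxy}hepta-1,5-dien-2-yl]-2-[(triethylsilyl)oxy]-7-oxabicyclo[4.1.0]heptan-3-yl (2R)-2-methylbutanoate
Product: 30 (1S,2R,3R,4S,6S)-4-[(3S)-4-[(2R)-3,3-dimethyloxiran-2-yl]-3-{[(2Z)-2-methylbut-2-enoyl]oxy}but-1-en-2-yl]-1-methyl-2-[(triethylsilyl)oxy]-7-oxabicyclo[4.1.0]heptan-3-yl (2R)-2-methylbutanoate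
Conditions: D-fructose-derived Shi ketone (30 mol%), Oxone, K2CO3, Bu4NHSO4 (cat.), MeCN/DMM/aq. Na2B4O7–EDTA buffer, 0 °C
Reagents that add atoms: potassium peroxymonosulfate (Oxone), [K+].[O-]S(=O)(=O)OO
Why: Shi asymmetric epoxidation: the chiral dioxirane formed from the fructose-derived ketone and Oxone epoxidises the electron-rich trisubstituted C10=C11 bond through a spiro transition state to give the (10R)-oxirane, while the deactivated 1,1-disubstituted and enoate alkenes are left alone.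

Step 17
Reactants: 30 (1S,2R,3R,4S,6S)-4-[(3S)-4-[(2R)-3,3-dimethyloxiran-2-yl]-3-{[(2Z)-2-methylbut-2-enoyl]oxy}but-1-en-2-yl]-1-methyl-2-[(triethylsilyl)oxy]-7-oxabicyclo[4.1.0]heptan-3-yl (2R)-2-methylbutanoate
Product: 31 (1R,2R,3R,4S,6S)-4-[(3S)-4-[(2R)-3,3-dimethyloxiran-2-yl]-3-{[(2Z)-2-methylbut-2-enoyl]oxy}but-1-en-2-yl]-2-hydroxy-1-methyl-7-oxabicyclo[4.1.0]heptan-3-yl (2R)-2-methylbutanoate (CNP0181486.1)
Conditions: HF·pyridine, pyridine, THF, 0 °C
Reagents that add atoms: none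
Why: Fluoride-mediated desilylation with pyridine-buffered HF removes the TES ether under weakly acidic, non-basic conditions, so neither acyl migration from O1 to O2 nor opening of either epoxide takes place.

**Compound list**
1 | (2E)-2-methylbut-2-enoic acid (tiglic acid) | C/C=C(\C)C(=O)O | starting material
2 | (2R)-2-methylbutanoic acid | CC[C@@H](C)C(=O)O | intermediate
3 | but-3-en-1-ol | C=CCCO | starting material
4 | 2-[(but-3-en-1-yloxy)methyl]naphthalene | C=CCCOCc1ccc2ccccc2c1 | intermediate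
5 | (2E)-but-2-enal (crotonaldehyde) | C/C=C/C=O | starting material
6 | (2E)-5-(naphthalen-2-ylmethoxy)pent-2-enal | O=C/C=C/CCOCc1ccc2ccccc2c1 | intermediate
7 | tert-butyl 3-oxopentanoate | CCC(=O)CC(=O)OC(C)(C)C | starting material
8 | tert-butyl (3R)-3-[2-(naphthalen-2-ylmethoxy)ethyl]-5-oxo-2-propanoylpentanoate (C2 epimers; Michael adduct) | c1ccc2cc(COCC[C@@H](C(C(=O)OC(C)(C)C)C(=O)CC)CC=O)ccc2c1 | intermediate (not isolated)
9 | (3R)-3-[2-(naphthalen-2-ylmethoxy)ethyl]-5-oxoheptanal | c1ccc2cc(COCC[C@@H](CC(=O)CC)CC=O)ccc2c1 | intermediate (not isolated)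
10 | (5S)-2-methyl-5-[2-(naphthalen-2-ylmethoxy)ethyl]cyclohex-2-en-1-one | c1ccc2cc(COCC[C@@H]3CC=C(C)C(=O)C3)ccc2c1 | intermediate
11 | trimethyl({(3S)-6-methyl-3-[2-(naphthalen-2-ylmethoxy)ethyl]cyclohexa-1,5-dien-1-yl}oxy)silane | c1ccc2cc(COCC[C@@H]3CC=C(C)C(O[Si](C)(C)C)=C3)ccc2c1 | intermediate (not isolated)
12 | (5S,6S)-2-methyl-5-[2-(naphthalen-2-ylmethoxy)ethyl]-6-[(trimethylsilyl)oxy]cyclohex-2-en-1-one | c1ccc2cc(COCC[C@@H]3CC=C(C)C(=O)[C@H]3O[Si](C)(C)C)ccc2c1 | intermediate (not isolated)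
13 | (5S,6S)-6-hydroxy-2-methyl-5-[2-(naphthalen-2-ylmethoxy)ethyl]cyclohex-2-en-1-one | c1ccc2cc(COCC[C@@H]3CC=C(C)C(=O)[C@H]3O)ccc2c1 | intermediate
14 | (1R,6S)-3-methyl-6-[2-(naphthalen-2-ylmethoxy)ethyl]-2-oxocyclohex-3-en-1-yl (2R)-2-methylbutanoate | c1ccc2cc(COCC[C@@H]3CC=C(C)C(=O)[C@@H]3OC(=O)[C@H](C)CC)ccc2c1 | intermediate
15 | (1R,2S,6S)-2-hydroxy-3-methyl-6-[2-(naphthalen-2-ylmethoxy)ethyl]cyclohex-3-en-1-yl (2R)-2-methylbutanoate | c1ccc2cc(COCC[C@@H]3CC=C(C)[C@H](O)[C@@H]3OC(=O)[C@H](C)CC)ccc2c1 | intermediate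
16 | (1R,2R,3R,4R,6S)-2-hydroxy-1-methyl-4-[2-(naphthalen-2-ylmethoxy)ethyl]-7-oxabicyclo[4.1.0]heptan-3-yl (2R)-2-methylbutanoate | c1ccc2cc(COCC[C@@H]3C[C@@H]4O[C@]4(C)[C@H](O)[C@@H]3OC(=O)[C@H](C)CC)ccc2c1 | intermediate
17 | (1S,2R,3R,4R,6S)-1-methyl-4-[2-(naphthalen-2-ylmethoxy)ethyl]-2-[(triethylsilyl)oxy]-7-oxabicyclo[4.1.0]heptan-3-yl (2R)-2-methylbutanoate | c1ccc2cc(COCC[C@@H]3C[C@@H]4O[C@]4(C)[C@H](O[Si](CC)(CC)CC)[C@@H]3OC(=O)[C@H](C)CC)ccc2c1 | intermediate
18 | (1S,2R,3R,4R,6S)-4-(2-hydroxyethyl)-1-methyl-2-[(triethylsilyl)oxy]-7-oxabicyclo[4.1.0]heptan-3-yl (2R)-2-methylbutanoate | OCC[C@@H]1C[C@@H]2O[C@]2(C)[C@H](O[Si](CC)(CC)CC)[C@@H]1OC(=O)[C@H](C)CC | intermediate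
19 | (1S,2R,3R,4S,6S)-1-methyl-4-(2-oxoethyl)-2-[(triethylsilyl)oxy]-7-oxabicyclo[4.1.0]heptan-3-yl (2R)-2-methylbutanoate | O=CC[C@@H]1C[C@@H]2O[C@]2(C)[C@H](O[Si](CC)(CC)CC)[C@@H]1OC(=O)[C@H](C)CC | intermediate
20 | formaldehyde | C=O | starting material
21 | (1S,2R,3R,4S,6S)-1-methyl-4-(3-oxoprop-1-en-2-yl)-2-[(triethylsilyl)oxy]-7-oxabicyclo[4.1.0]heptan-3-yl (2R)-2-methylbutanoate | C=C(C=O)[C@@H]1C[C@@H]2O[C@]2(C)[C@H](O[Si](CC)(CC)CC)[C@@H]1OC(=O)[C@H](C)CC | intermediate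
22 | 4,4,5,5-tetramethyl-2-(prop-2-en-1-yl)-1,3,2-dioxaborolane (allylboronic acid pinacol ester) | C=CCB1OC(C)(C)C(C)(C)O1 | starting material
23 | O8-(4,4,5,5-tetramethyl-1,3,2-dioxaborolan-2-yl) derivative of 24 (boronate ester) | C=C([C@H](CC=C)OB3OC(C)(C)C(C)(C)O3)[C@@H]1C[C@@H]2O[C@]2(C)[C@H](O[Si](CC)(CC)CC)[C@@H]1OC(=O)[C@H](C)CC | intermediate (not isolated)
24 | (1S,2R,3R,4S,6S)-4-[(3S)-3-hydroxyhexa-1,5-dien-2-yl]-1-methyl-2-[(triethylsilyl)oxy]-7-oxabicyclo[4.1.0]heptan-3-yl (2R)-2-methylbutanoate | C=C([C@H](CC=C)O)[C@@H]1C[C@@H]2O[C@]2(C)[C@H](O[Si](CC)(CC)CC)[C@@H]1OC(=O)[C@H](C)CC | intermediate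
25 | 2-methylbut-2-ene | CC=C(C)C | starting material
26 | (1S,2R,3R,4S,6S)-4-[(3S)-3-hydroxy-6-methylhepta-1,5-dien-2-yl]-1-methyl-2-[(triethylsilyl)oxy]-7-oxabicyclo[4.1.0]heptan-3-yl (2R)-2-methylbutanoate | C=C([C@H](CC=C(C)C)O)[C@@H]1C[C@@H]2O[C@]2(C)[C@H](O[Si](CC)(CC)CC)[C@@H]1OC(=O)[C@H](C)CC | intermediate
27 | (2Z)-2-methylbut-2-enoic acid (angelic acid) | C/C=C(/C)C(=O)O | starting material
28 | (2Z)-2-methylbut-2-enoic 2,4,6-trichlorobenzoic anhydride | C/C=C(/C)C(=O)OC(=O)c1c(Cl)cc(Cl)cc1Cl | intermediate (not isolated)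
29 | (1S,2R,3R,4S,6S)-1-methyl-4-[(3S)-6-methyl-3-{[(2Z)-2-methylbut-2-enoyl]oxy}hepta-1,5-dien-2-yl]-2-[(triethylsilyl)oxy]-7-oxabicyclo[4.1.0]heptan-3-yl (2R)-2-methylbutanoate | C=C([C@H](CC=C(C)C)OC(=O)/C(C)=C\C)[C@@H]1C[C@@H]2O[C@]2(C)[C@H](O[Si](CC)(CC)CC)[C@@H]1OC(=O)[C@H](C)CC | intermediate
30 | (1S,2R,3R,4S,6S)-4-[(3S)-4-[(2R)-3,3-dimethyloxiran-2-yl]-3-{[(2Z)-2-methylbut-2-enoyl]oxy}but-1-en-2-yl]-1-methyl-2-[(triethylsilyl)oxy]-7-oxabicyclo[4.1.0]heptan-3-yl (2R)-2-methylbutanoate | C=C([C@H](C[C@H]1OC1(C)C)OC(=O)/C(C)=C\C)[C@@H]1C[C@@H]2O[C@]2(C)[C@H](O[Si](CC)(CC)CC)[C@@H]1OC(=O)[C@H](C)CC | intermediate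
31 | (1R,2R,3R,4S,6S)-4-[(3S)-4-[(2R)-3,3-dimethyloxiran-2-yl]-3-{[(2Z)-2-methylbut-2-enoyl]oxy}but-1-en-2-yl]-2-hydroxy-1-methyl-7-oxabicyclo[4.1.0]heptan-3-yl (2R)-2-methylbutanoate (CNP0181486.1) | C=C([C@H](C[C@H]1OC1(C)C)OC(=O)/C(C)=C\C)[C@@H]1C[C@@H]2O[C@]2(C)[C@H](O)[C@@H]1OC(=O)[C@H](C)CC | target

**Step count and weak points**
Total: 17 steps. Longest linear sequence: 16 steps (steps 2–17, from but-3-en-1-ol); step 1 is the convergent acid branch.

Most likely to fail: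

Step 5 (Rubottom oxidation; the trans/cis ratio at C1 and competing γ-oxidation are uncertain). The fallback sets out from enone 10 and replaces enolate chemistry by radical α′-acetoxylation: Mn(OAc)3·2H2O in benzene at reflux gives (1S,6S)-3-methyl-6-[2-(naphthalen-2-ylmethoxy)ethyl]-2-oxocyclohex-3-en-1-yl acetate F1 (the trans isomer is separated). Brief methanolysis (K2CO3, MeOH, 0 °C) then returns to the route at ketol 13.

Step 6 (Mitsunobu inversion of a hindered acyloin with an aliphatic acid; retention, elimination or low conversion are possible). The fallback sets out from enone 10 and forms the C1–O bond by carboxylate displacement of a halide instead of activating an alcohol. The silyl dienol ether 11 is brominated (NBS, THF, −78 °C) to (5S,6S)-6-bromo-2-methyl-5-[2-(naphthalen-2-ylmethoxy)ethyl]cyclohex-2-en-1-one F2. SN2 displacement with caesium (2R)-2-methylbutanoate F3 (from acid 2 and Cs2CO3) in DMF at 0 °C inverts C1 and returns to the route at ester 14.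

Step 13 (catalyst-controlled allylboration of a 2-substituted acrolein next to existing stereocentres; the C8 diastereoselectivity may be low). The fallback sets out from the unseparated step-13 product, alcohol 24 mixed with its C8 epimer (1S,2R,3R,4S,6S)-4-[(3R)-3-hydroxyhexa-1,5-dien-2-yl]-1-methyl-2-[(triethylsilyl)oxy]-7-oxabicyclo[4.1.0]heptan-3-yl (2R)-2-methylbutanoate F4, and sets C8 by ketone reduction instead of C–C bond formation. Dess–Martin oxidation gives the dienone (1S,2R,3R,4S,6S)-1-methyl-4-(3-oxohexa-1,5-dien-2-yl)-2-[(triethylsilyl)oxy]-7-oxabicyclo[4.1.0]heptan-3-yl (2R)-2-methylbutanoate F5. Corey–Bakshi–Shibata reduction ((R)-Me-CBS, catecholborane, toluene, −78 °C; alkenyl as the large group) then returns to the route at diastereomerically pure 24.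

**Further compounds**
F1 | step 5 | (1S,6S)-3-methyl-6-[2-(naphthalen-2-ylmethoxy)ethyl]-2-oxocyclohex-3-en-1-yl acetate | c1ccc2cc(COCC[C@@H]3CC=C(C)C(=O)[C@H]3OC(C)=O)ccc2c1
F2 | step 6 | (5S,6S)-6-bromo-2-methyl-5-[2-(naphthalen-2-ylmethoxy)ethyl]cyclohex-2-en-1-one | c1ccc2cc(COCC[C@@H]3CC=C(C)C(=O)[C@H]3Br)ccc2c1
F3 | step 6 | caesium (2R)-2-methylbutanoate | CC[C@@H](C)C(=O)[O-].[Cs+]
F4 | step 13 | (1S,2R,3R,4S,6S)-4-[(3R)-3-hydroxyhexa-1,5-dien-2-yl]-1-methyl-2-[(triethylsilyl)oxy]-7-oxabicyclo[4.1.0]heptan-3-yl (2R)-2-methylbutanoate | C=C([C@@H](CC=C)O)[C@@H]1C[C@@H]2O[C@]2(C)[C@H](O[Si](CC)(CC)CC)[C@@H]1OC(=O)[C@H](C)CC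
F5 | step 13 | (1S,2R,3R,4S,6S)-1-methyl-4-(3-oxohexa-1,5-dien-2-yl)-2-[(triethylsilyl)oxy]-7-oxabicyclo[4.1.0]heptan-3-yl (2R)-2-methylbutanoate | C=C(C(=O)CC=C)[C@@H]1C[C@@H]2O[C@]2(C)[C@H](O[Si](CC)(CC)CC)[C@@H]1OC(=O)[C@H](C)CC
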